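All runs were computed on assumed constants, and the scatter is random.

Watch the split. Electrophile leaves by two routes, into target and into something the readings don't show, so count the lost part as what has reacted minus target.

| setting | birch | alder | cedar | flask |
|---|---|---|---|---|
| electrophile | 0.17 M | 0.38 M | 0.25 M | 0.25 M |
| nucleophile | 1.1 equiv | 1.1 equiv | 1.1 equiv | 1.10 equiv |
| free base | 0.50 equiv | 0.50 equiv | 0.50 equiv | 0.500 equiv |
| protic impurity | 0.125 M | 0.125 M | 0.25 M | 0.125 M |
| remark | run made earlier | run made earlier | run made earlier |  |
| time |  |  |  | 20 min |

| run | time / min | electrophile / % | target / % |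
|---|---|---|---|
| birch | 2.00 | 86 | 4 |
| birch | 4.00 | 77 | 9 |
| birch | 6.00 | 67 | 13 |
| birch | 8.00 | 63 | 16 |
| birch | 10.0 | 58 | 19 |
| birch | 12.0 | 51 | 20 |
| alder | 0.833 | 92 | 4 |
| alder | 2.50 | 77 | 14 |
| alder | 4.00 | 71 | 15 |
| alder | 6.00 | 59 | 24 |
| alder | 10.0 | 51 | 35 |
| alder | 12.0 | 43 | 36 |
| cedar | 2.50 | 76 | 11 |
| cedar | 5.00 | 59 | 14 |
| cedar | 8.00 | 46 | 21 |
| cedar | 10.0 | 37 | 25 |
| cedar | 12.0 | 33 | 22 |

(readings scatter by 1.5 percentage points)

- the earlier runs do not show how much of nucleophile is bound; that part of a forecast is a guess

- part of the electrophile that has reacted at 20 min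
- share of the unused nucleophile that is free and not bound as protonated nucleophile, at 20 min

Divide one rate by the other. If both routes are first order in electrophile, c(electrophile) and time drop out, and target gained per electrophile lost follows c(nucleophile)/c(protic impurity). Take target over lost at the last reading of each run and divide by that ratio as charged. These readings, with their scatter, average 0.473: this is the split constant, a selectivity factor.

Cedar looks nearly like your flask, with the same electrophile and the same equivalents, but its charged ratio is 1.10 and your flask's is 2.20, twice as much. Cedar's last reading shows 22 % target against 45.0 % lost, more lost than made, because the split constant times cedar's ratio gives target over lost of 0.520, below one. My reckoning for your flask is target over lost near 1.04.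

The forecast says 66 % reacted and 72 % of the unused nucleophile free, on the ground that “a second route is consuming it”.

The flask gives 65.7 % reacted and 73.4 % free, so the forecast held.

    electrophile + protic impurity → quenched substrate (k = 0.00536 M⁻¹ s⁻¹)
    nucleophile + acid set free ⇌ protonated nucleophile, settled at all times (K = 756 M⁻¹)
    electrophile + nucleophile → acid set free + target (k = 0.00265 M⁻¹ s⁻¹)
    acid set free + free base ⇌ salt of the base, settled at all times (K = 957 M⁻¹)
    target → over-reaction product (k = 3.40 × 10⁻⁵ s⁻¹)

In this flask electrophile goes to target 1.2 times as fast as to quenched substrate at 5.83 min, and 1.4 times as fast at 20.0 min. At 20.0 min this flask holds 34.8 % target against 30.1 % quenched substrate, a ratio of 1.16 against the reckoned 1.04. For the neighbour with 0.21 M of protic impurity the split constant gives 0.619, and at 20.0 min that neighbour holds 30.8 % target against 45.3 % quenched substrate, a ratio of 0.680.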